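If you repeat the midnight flask, watch how much target disappears per hour as a concentration, not as a percentage of what is still there.

| setting | midnight | summer | flask |
|---|---|---|---|
| substrate | 0.25 M | 0.17 M | 0.25 M |
| remark | the very flask that is asked about, followed so far | run made earlier |  |
| time |  |  | 25 h |

| run | time / h | target / % | isomer of the product / % |
|---|---|---|---|
| midnight | 0.417 | 80 | 1 |
| midnight | 1.00 | 96 | 3 |
| midnight | 2.00 | 93 | 2 |
| midnight | 5.00 | 91 | 2 |
| summer | 0.833 | 92 | 4 |
| summer | 2.00 | 90 | 1 |
| summer | 4.00 | 87 | 4 |
| summer | 10.0 | 70 | 6 |

(scatter of a reading: 1.5 percentage points)

- ratio of target to isomer of the product at 15 s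
- ratio of target to isomer of the product at 25 h

Minutes of the meeting. The first speaker noted that the midnight run read its highest target, 96%, at 1.00 h, and that the loss afterwards was the open question. The second speaker turned the percentages into concentrations. In the summer run c(target) fell from 92% to 70% of the charge between 0.833 h and 10.0 h, and she proposed this fall per hour as the loss rate 4.08 mM h⁻¹. The midnight run read 3.12 mM h⁻¹, but she trusted the summer figure more, since its span is longer and each reading scatters by 1.5 percentage points.

A third member suggested that a fast equilibrium might hold free target at a fixed low level. Loss from that level would be zero-order, so its rate would stay constant as a concentration and a smaller charge would lose more in percent per hour, as the summer run did.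

The chair's own reckoning for the midnight flask ran the loss rate from the highest target reading of the midnight run to 25 h, leaving 56.8% target. Divided by the highest isomer reading of either run, the 6% of the summer run at 10.0 h, that gave a ratio of 9.47. He offered no early ratio, because the first isomer reading of the midnight run, 1%, lies below the scatter.

The forecast gave 40 (18 to 150) at 15 s and 10 (3 to 25) at 25 h, holding that “The target then slowly decays, at about 0.015–0.03 per hour, perhaps accelerating in the summer run”. The chair's 9.47 is his own figure and stands a little below the forecast's.

    target ⇌ isomer of the product (k = 1.58 × 10⁻⁵ s⁻¹)
    substrate + target ⇌ idle adduct, settled at all times (K = 4.68 M⁻¹)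
    substrate ⇌ isomer of the product (K = 8.74, k = 1.92 × 10⁻⁵ s⁻¹)
    crystals ⇌ target, rate k4*(cs4 - [target]) while solid is left; crystals form when [target] > cs4 (solubility = 3.20 mM, k = 0.0661 s⁻¹)
    substrate ⇌ target (K = 0.894, k = 0.00120 s⁻¹)
    target → over-reaction product (k = 3.19 × 10⁻⁴ s⁻¹)

The midnight flask gives 61.9 at 15 s and 12.0 at 25 h. At that end it holds 56.8% target, crystals of 55.5% counted within it, beside 4.73% isomer of the product. The loss rate, run over the chair's hours, comes to 39.2% of this charge, and at 25 h the flask holds 37.0% over-reaction product. On the neighbour charged with 1.0 M, the same loss rate over the same hours comes to 9.79% of its charge, and at 25 h that neighbour holds 9.61% over-reaction product.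

Readings and results stem from a simulated flask with made-up constants.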